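**Plan**
- Retrosynthesis: the five O–benzyl bonds are cut first, then the central aryl–C(=O) bond and the two outer aryl–butanoyl bonds. Last, three ring C–C bonds in each outer ring are cut, leading to a central bis(siloxyalkyne) and two molecules of 3-methoxy-4-methylcyclobutenone.
- Enabling feature: in each outer ring the hydroxyl-bearing carbon lies between the CH2-bearing carbon and the methyl-bearing carbon, and a second oxygen sits meta to it. This is a resorcinol with the alkyne-derived substituent between its two oxygens, the pattern a vinylketene/siloxyalkyne benzannulation delivers.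
- Forward: the central ring is present from the start (phloroglucinol → tribenzyl ether → dibromide → bis(arylacetate) → bis(siloxyalkyne)). Both outer rings then form at once in the twofold benzannulation.
- Acyl groups follow: butanoyl on the outer rings by O-acylation and Fries shift, then 2-methylbutanoyl at the last free aromatic C–H, then global hydrogenolysis.
- Stereochemistry: the only stereocentre, (S) at C2 of the 2-methylbutanoyl group, comes from (S)-2-methylbutanoic acid and enters in the penultimate step under non-basic conditions.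

Key step: step 7

Remark: cyclobutenone 15 is used as the racemate because its stereocentre is destroyed in step 7, and volatile methoxyacetylene 12 is handled as a cold ethereal solution.

**Route**

Step 1
Reactants: 1 phloroglucinol
Product: 2 1,3,5-tris(benzyloxy)benzene
Conditions: BnBr (3.3 equiv), K2CO3, DMF, rt → 60 °C
Reagents that add atoms: benzyl bromide, BrCc1ccccc1
Why: Williamson etherification, in which a carbonate base in a dipolar aprotic solvent favours O- over C-benzylation of the phloroglucinol anion and the crystalline tris-ether can be separated from C-benzylated by-products.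

Step 2
Reactants: 2 1,3,5-tris(benzyloxy)benzene
Product: 3 1,3,5-tris(benzyloxy)-2,4-dibromobenzene
Conditions: NBS (2.05 equiv), CH2Cl2, −20 → 0 °C, dark
Reagents that add atoms: N-bromosuccinimide, O=C1CCC(=O)N1Br
Why: Electrophilic aromatic bromination of a ring whose three C–H positions are equivalent; each bromine lowers the ring reactivity, so two equivalents should stop at the dibromide and leave the third C–H for the late acylation.

Step 3
Reactants: 3 1,3,5-tris(benzyloxy)-2,4-dibromobenzene, 4 ethyl bromoacetate
Product: 6 diethyl 2,2'-[2,4,6-tris(benzyloxy)-1,3-phenylene]diacetate, via Reformatsky reagent 5 (not isolated)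
Conditions: 4 (3 equiv), Zn dust (TMSCl-activated), THF, 40 °C; then 3, Pd(dba)2 (bis(dibenzylideneacetone)palladium, zerovalent palladium, 5 mol%), 1,2,3,4,5-pentaphenyl-1'-(di-tert-butylphosphino)ferrocene (Q-phos, 5 mol%), THF, 60 °C
Reagents that add atoms: none
Why: Palladium-catalysed α-arylation of an ester zinc enolate (Reformatsky–Negishi coupling), in which the bulky electron-rich phosphine drives oxidative addition into the hindered, electron-rich C–Br bonds and the weakly basic zinc enolate transfers the CH2CO2Et group without Claisen condensation or harm to the benzyl ethers.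

Step 4
Reactants: 6 diethyl 2,2'-[2,4,6-tris(benzyloxy)-1,3-phenylene]diacetate, 7 dibromomethane
Product: 9 1,3,5-tris(benzyloxy)-2,4-bis[3-(triisopropylsilyloxy)prop-2-yn-1-yl]benzene, via dilithium bis(ynolate) 8 (not isolated)
Conditions: 7 (4.4 equiv), LiTMP (lithium 2,2,6,6-tetramethylpiperidide), THF, −78 °C, then 6; LiHMDS (LiN(SiMe3)2), −78 → −20 °C; n-BuLi, −78 → 0 °C; TIPSCl (i-Pr3SiCl), −78 °C → rt; chromatography on Et3N-deactivated silica
Reagents that add atoms: chlorotriisopropylsilane, CC(C)[Si](Cl)(C(C)C)C(C)C
Why: Kowalski ester homologation intercepted at the ynolate stage, in which LiCHBr2 adds to each ester carbonyl faster than it enolises the hindered arylacetate, the derived dibromo ketone enolate undergoes Br–Li exchange and 1,2-shift of the arylmethyl group to the carbenoid carbon, and the bulky silyl chloride traps the ynolate on oxygen.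

Step 5
Reactants: 10 2-chloro-1,1-dimethoxyethane
Product: 12 methoxyacetylene, via sodium methoxyacetylide 11 (not isolated)
Conditions: NaNH2 (3 equiv), liquid NH3, −33 °C; then aqueous NH4Cl, −70 °C; distilled into cold Et2O
Reagents that add atoms: none
Why: Twofold base-induced elimination (loss of methanol, then of HCl) from the chloroacetal, the classical alkoxyacetylene preparation, with the alkyne held as its sodium acetylide until the cold quench.

Step 6
Reactants: 12 methoxyacetylene, 13 propanoyl chloride
Product: 15 3-methoxy-4-methylcyclobut-2-en-1-one (racemic), via methylketene 14 (not isolated)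
Conditions: Et3N, Et2O, 0 °C → rt, slow addition of 13 to excess 12
Reagents that add atoms: none
Why: Dehydrochlorination gives methylketene, which undergoes the regioselective ketene–ynol ether (2+2) cycloaddition (the nucleophilic terminal carbon of 12 attacks the ketene carbonyl carbon), placing methoxy at C3 and methyl at C4; slow addition into excess alkyne disfavours ketene dimerisation, and the C4 stereocentre forms as a racemate of no consequence.

Step 7
Reactants: 9 1,3,5-tris(benzyloxy)-2,4-bis[3-(triisopropylsilyloxy)prop-2-yn-1-yl]benzene, 15 3-methoxy-4-methylcyclobut-2-en-1-one (3 equiv)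
Product: 19 2,2'-{[2,4,6-tris(benzyloxy)-1,3-phenylene]bis(methylene)}bis[5-methoxy-6-methyl-3-(triisopropylsilyloxy)phenol], via vinylketene 16 (not isolated), via bis(vinylcyclobutenone) 17 (not isolated), via bis(dienylketene) 18 (not isolated)
Conditions: toluene (degassed), 80 °C then 110 °C, sealed tube, argon
Reagents that add atoms: none
Why: On heating, 15 opens by 4π-electrocyclic ring opening to the 3-methoxy vinylketene 16, which adds to each siloxyalkyne of 9 in a (2+2) cycloaddition to give the 4-vinylcyclobutenone 17; this opens again to the dienylketene 18, which cyclises and tautomerises to the phenol. The closest known reaction type is the Danheiser benzannulation of cyclobutenones with siloxyalkynes to resorcinol monosilyl ethers, together with the classical conversion of 3-alkoxycyclobutenones and alkoxyacetylenes into resorcinol ethers, here run twice on one substrate. Each outer benzene ring is closed by thermal 6π-electrocyclisation of a dienylketene (bond from the future C–OH carbon to the methyl-bearing carbon), after the cycloaddition has made the bonds from the C–OH carbon to the bridge-bearing carbon and from the siloxy-bearing carbon to the C–H carbon. No stereocentre is created, and the one in racemic 15 becomes a planar ring carbon. The step needs the regiochemistry of the ketene–alkyne union, which the polarisation of the siloxyalkyne secures: its carbon remote from oxygen is the nucleophile and bonds to the electrophilic ketene carbonyl carbon, so the arylmethyl substituent ends up between the two oxygens. The two alkyne arms are insulated by the central ring and should react independently, the benzyl ethers are thermally inert, and the new phenols, each flanked by two ortho substituents, should be slow to trap excess ketene.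

Step 8
Reactants: 19 2,2'-{[2,4,6-tris(benzyloxy)-1,3-phenylene]bis(methylene)}bis[5-methoxy-6-methyl-3-(triisopropylsilyloxy)phenol]
Product: 20 1,3,5-tris(benzyloxy)-2,4-bis{[2-(benzyloxy)-4-methoxy-3-methyl-6-(triisopropylsilyloxy)phenyl]methyl}benzene
Conditions: NaH, BnBr, Bu4NI (cat.), DMF, 0 °C → rt
Reagents that add atoms: benzyl bromide, BrCc1ccccc1
Why: Williamson etherification of the two hindered phenols through their sodium phenoxides, which the triisopropylsilyl ethers tolerate; benzyl is chosen so that these oxygens are released together with the three central ones in the last step.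

Step 9
Reactants: 20 1,3,5-tris(benzyloxy)-2,4-bis{[2-(benzyloxy)-4-methoxy-3-methyl-6-(triisopropylsilyloxy)phenyl]methyl}benzene, 21 butanoic anhydride
Product: 23 1,3,5-tris(benzyloxy)-2,4-bis{[2-(benzyloxy)-6-(butanoyloxy)-4-methoxy-3-methylphenyl]methyl}benzene, via bis(phenol) 22 (not isolated)
Conditions: TBAF (Bu4NF, 2.2 equiv), THF, 0 °C; then 21 (excess), DMAP (cat.), 0 °C → rt
Reagents that add atoms: none
Why: Fluoride cleavage of the aryl silyl ethers followed by in situ acylation of the liberated phenoxides (DMAP-assisted acyl transfer); only the oxygen silylated in the annulation is freed, so the butanoate is placed next to the one unsubstituted carbon of each outer ring.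

Step 10
Reactants: 23 1,3,5-tris(benzyloxy)-2,4-bis{[2-(benzyloxy)-6-(butanoyloxy)-4-methoxy-3-methylphenyl]methyl}benzene
Product: 24 1,3,5-tris(benzyloxy)-2,4-bis{[2-(benzyloxy)-5-butanoyl-6-hydroxy-4-methoxy-3-methylphenyl]methyl}benzene
Conditions: TiCl4 (2.5 equiv), CH2Cl2, −40 → 0 °C; then cold dilute aqueous HCl
Reagents that add atoms: none
Why: Lewis acid-mediated Fries rearrangement, in which the acyl group can only go to the one free ortho carbon of each outer ring (the other ortho and the para positions are substituted), a position activated by three oxygen substituents, so the shift should occur cold within the titanium phenoxide ion pair and end as the chelate of the ortho-hydroxy ketone while the benzyl aryl ethers survive the short exposure.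

Step 11
Reactants: 24 1,3,5-tris(benzyloxy)-2,4-bis{[2-(benzyloxy)-5-butanoyl-6-hydroxy-4-methoxy-3-methylphenyl]methyl}benzene, 25 (S)-2-methylbutanoic acid
Product: 27 (S)-1-[2,4,6-tris(benzyloxy)-3,5-bis{[2-(benzyloxy)-5-butanoyl-6-hydroxy-4-methoxy-3-methylphenyl]methyl}phenyl]-2-methylbutan-1-one, via (S)-2-methylbutanoyl chloride 26 (not isolated)
Conditions: 25 (1.5 equiv), (COCl)2, DMF (cat.), CH2Cl2, 0 °C → rt, concentrated; then 24, TiCl4 (4 equiv), CH2Cl2, −78 → −20 °C
Reagents that add atoms: none
Why: Base-free chlorination of the acid (Vilsmeier-type activation, no ketene pathway) followed by Friedel–Crafts acylation at the single remaining aromatic C–H of the molecule, the electron-rich central position between two benzyloxy groups; TiCl4 masks the two ortho-hydroxy ketones as chelates against O-acylation, no new stereocentre is formed, and the low temperature should carry the (S)-centre of 25 over unchanged.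

Step 12
Reactants: 27 (S)-1-[2,4,6-tris(benzyloxy)-3,5-bis{[2-(benzyloxy)-5-butanoyl-6-hydroxy-4-methoxy-3-methylphenyl]methyl}phenyl]-2-methylbutan-1-one
Product: 28 agrimol B
Conditions: H2 (1 atm), Pd/C (10% palladium on carbon), EtOAc–MeOH, rt
Reagents that add atoms: none
Why: Hydrogenolysis of the five benzyl aryl ethers under neutral conditions, which should leave the hydrogen-bonded aryl ketones and the diarylmethane bridges unreduced and cannot epimerise the α-branched ketone.

**Compound list**

1 | phloroglucinol (benzene-1,3,5-triol) | Oc1cc(O)cc(O)c1 | starting material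
2 | 1,3,5-tris(benzyloxy)benzene | c1c(OCc2ccccc2)cc(OCc2ccccc2)cc1OCc1ccccc1 | intermediate
3 | 1,3,5-tris(benzyloxy)-2,4-dibromobenzene | c1c(OCc2ccccc2)c(Br)c(OCc2ccccc2)c(Br)c1OCc1ccccc1 | intermediate
4 | ethyl bromoacetate | CCOC(=O)CBr | starting material
5 | ethyl (bromozincio)acetate (Reformatsky reagent) | CCOC(=O)C[Zn]Br | intermediate
6 | diethyl 2,2'-[2,4,6-tris(benzyloxy)-1,3-phenylene]diacetate | c1c(OCc2ccccc2)c(CC(=O)OCC)c(OCc2ccccc2)c(CC(=O)OCC)c1OCc1ccccc1 | intermediate
7 | dibromomethane | BrCBr | starting material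
8 | dilithium 3,3'-[2,4,6-tris(benzyloxy)-1,3-phenylene]bis(prop-1-yn-1-olate) | [Li+].[Li+].c1c(OCc2ccccc2)c(CC#C[O-])c(OCc2ccccc2)c(CC#C[O-])c1OCc1ccccc1 | intermediate
9 | 1,3,5-tris(benzyloxy)-2,4-bis[3-(triisopropylsilyloxy)prop-2-yn-1-yl]benzene | c1c(OCc2ccccc2)c(CC#CO[Si](C(C)C)(C(C)C)C(C)C)c(OCc2ccccc2)c(CC#CO[Si](C(C)C)(C(C)C)C(C)C)c1OCc1ccccc1 | intermediate
10 | 2-chloro-1,1-dimethoxyethane | COC(CCl)OC | starting material
11 | sodium methoxyacetylide | [Na+].[C-]#COC | intermediate
12 | methoxyacetylene (methoxyethyne) | C#COC | intermediate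
13 | propanoyl chloride | CCC(=O)Cl | starting material
14 | methylketene (prop-1-en-1-one) | CC=C=O | intermediate
15 | 3-methoxy-4-methylcyclobut-2-en-1-one (racemic) | COC1=CC(=O)C1C | intermediate
16 | 3-methoxypenta-1,3-dien-1-one (vinylketene, alkene geometry not fixed) | O=C=CC(OC)=CC | intermediate
17 | 1,3,5-tris(benzyloxy)-2,4-bis{[4-(1-methoxyprop-1-enyl)-3-(triisopropylsilyloxy)-1-oxocyclobut-2-en-2-yl]methyl}benzene (diastereomer mixture) | c1c(OCc2ccccc2)c(CC2=C(O[Si](C(C)C)(C(C)C)C(C)C)C(C(OC)=CC)C2=O)c(OCc2ccccc2)c(CC2=C(O[Si](C(C)C)(C(C)C)C(C)C)C(C(OC)=CC)C2=O)c1OCc1ccccc1 | intermediate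
18 | bis(dienylketene): each arm ArCH2–C(=C=O)–C(OSi(i-Pr)3)=CH–C(OMe)=CHMe on the tribenzylated central ring | c1c(OCc2ccccc2)c(CC(=C=O)C(O[Si](C(C)C)(C(C)C)C(C)C)=CC(OC)=CC)c(OCc2ccccc2)c(CC(=C=O)C(O[Si](C(C)C)(C(C)C)C(C)C)=CC(OC)=CC)c1OCc1ccccc1 | intermediate
19 | 2,2'-{[2,4,6-tris(benzyloxy)-1,3-phenylene]bis(methylene)}bis[5-methoxy-6-methyl-3-(triisopropylsilyloxy)phenol] | c1c(OCc2ccccc2)c(Cc2c(O)c(C)c(OC)cc2O[Si](C(C)C)(C(C)C)C(C)C)c(OCc2ccccc2)c(Cc2c(O)c(C)c(OC)cc2O[Si](C(C)C)(C(C)C)C(C)C)c1OCc1ccccc1 | intermediate
20 | 1,3,5-tris(benzyloxy)-2,4-bis{[2-(benzyloxy)-4-methoxy-3-methyl-6-(triisopropylsilyloxy)phenyl]methyl}benzene | c1c(OCc2ccccc2)c(Cc2c(OCc3ccccc3)c(C)c(OC)cc2O[Si](C(C)C)(C(C)C)C(C)C)c(OCc2ccccc2)c(Cc2c(OCc3ccccc3)c(C)c(OC)cc2O[Si](C(C)C)(C(C)C)C(C)C)c1OCc1ccccc1 | intermediate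
21 | butanoic anhydride | CCCC(=O)OC(=O)CCC | starting material
22 | 2,2'-{[2,4,6-tris(benzyloxy)-1,3-phenylene]bis(methylene)}bis[3-(benzyloxy)-5-methoxy-4-methylphenol] (present in the flask as its tetrabutylammonium phenoxide) | c1c(OCc2ccccc2)c(Cc2c(OCc3ccccc3)c(C)c(OC)cc2O)c(OCc2ccccc2)c(Cc2c(OCc3ccccc3)c(C)c(OC)cc2O)c1OCc1ccccc1 | intermediate
23 | 1,3,5-tris(benzyloxy)-2,4-bis{[2-(benzyloxy)-6-(butanoyloxy)-4-methoxy-3-methylphenyl]methyl}benzene | c1c(OCc2ccccc2)c(Cc2c(OCc3ccccc3)c(C)c(OC)cc2OC(=O)CCC)c(OCc2ccccc2)c(Cc2c(OCc3ccccc3)c(C)c(OC)cc2OC(=O)CCC)c1OCc1ccccc1 | intermediate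
24 | 1,3,5-tris(benzyloxy)-2,4-bis{[2-(benzyloxy)-5-butanoyl-6-hydroxy-4-methoxy-3-methylphenyl]methyl}benzene | c1c(OCc2ccccc2)c(Cc2c(OCc3ccccc3)c(C)c(OC)c(C(=O)CCC)c2O)c(OCc2ccccc2)c(Cc2c(OCc3ccccc3)c(C)c(OC)c(C(=O)CCC)c2O)c1OCc1ccccc1 | intermediate
25 | (S)-2-methylbutanoic acid | CC[C@H](C)C(=O)O | starting material
26 | (S)-2-methylbutanoyl chloride | CC[C@H](C)C(=O)Cl | intermediate
27 | (S)-1-[2,4,6-tris(benzyloxy)-3,5-bis{[2-(benzyloxy)-5-butanoyl-6-hydroxy-4-methoxy-3-methylphenyl]methyl}phenyl]-2-methylbutan-1-one | CC[C@H](C)C(=O)c1c(OCc2ccccc2)c(Cc2c(OCc3ccccc3)c(C)c(OC)c(C(=O)CCC)c2O)c(OCc2ccccc2)c(Cc2c(OCc3ccccc3)c(C)c(OC)c(C(=O)CCC)c2O)c1OCc1ccccc1 | intermediate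
28 | agrimol B, (S)-1-{3,5-bis[(3-butanoyl-2,6-dihydroxy-4-methoxy-5-methylphenyl)methyl]-2,4,6-trihydroxyphenyl}-2-methylbutan-1-one | CCCC(=O)c1c(O)c(Cc2c(O)c(Cc3c(O)c(C)c(OC)c(C(=O)CCC)c3O)c(O)c(C(=O)[C@@H](C)CC)c2O)c(O)c(C)c1OC | target

**Step count**

Total: 12 steps. Longest linear sequence: 10 steps (steps 1–4 and 7–12).

**Steps most likely to fail**

Step 7. The donor-stabilised (vinylogous ester) cyclobutenone may open too slowly, so that thermal 1,3-silyl migration of the siloxyalkyne to a silylketene, ketene dimerisation or stalling after the first annulation overtakes the cascade. The fallback makes the same vinylketene 16 without a thermal ring opening. Commercial methyl 3-oxopentanoate is converted with trimethyl orthoformate and catalytic H2SO4 in methanol into methyl (E)-3-methoxypent-2-enoate F1. Saponification (LiOH, aqueous THF, then acid) gives (E)-3-methoxypent-2-enoic acid F2, and oxalyl chloride gives (E)-3-methoxypent-2-enoyl chloride F3. Slow addition of F3 to 9 and Et3N in CH2Cl2 at 0 °C → rt releases 16 by 1,4-dehydrochlorination, where it is trapped by the siloxyalkynes as 17. Gentle warming in toluene (60–80 °C) then completes the sequence. This fallback sets out from 9 and returns to the route at 19.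

Step 4. LiCHBr2 may enolise the arylacetate instead of adding to it, excess n-BuLi may metalate the benzyl ethers or the central C–H during the ynolate rearrangement, and conversion of the second ester may be incomplete. The fallback sets out from 6. DIBAL-H (i-Bu2AlH, CH2Cl2, −78 °C) gives 2,2'-[2,4,6-tris(benzyloxy)-1,3-phenylene]diacetaldehyde F4, and Corey–Fuchs olefination (CBr4, PPh3) gives the bis(1,1-dibromoalkene) F5. n-BuLi in THF at −78 °C converts F5 into the bis(lithium acetylide) F6. Oxidation of F6 in the same flask with lithium tert-butyl peroxide (LiOOt-Bu) gives ynolate 8, which is silylated on oxygen with TIPSOTf (i-Pr3SiOSO2CF3). The fallback returns to the route at 9.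

Step 10. The acylium fragment may escape from the titanium phenoxide and be captured by the free C–H of the central ring (cross-over acylation), and the Lewis acid may cleave benzyl ethers. The fallback sets out from bis(phenol) 22, isolated by aqueous work-up after TBAF treatment of 20. Phenol-directed ortho-formylation (MgCl2, Et3N, paraformaldehyde, MeCN, reflux; Casiraghi–Skattebøl conditions) can only touch the outer rings and should give the bis(salicylaldehyde) F7. Addition of n-PrMgBr (excess, THF, 0 °C) gives the bis(carbinol) F8 as a diastereomer mixture. Oxidation of the benzylic alcohols with activated MnO2 (CH2Cl2, rt) returns to the route at 24.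

**Further compounds**

F1 | step 7 | methyl (E)-3-methoxypent-2-enoate | CO/C(CC)=C/C(=O)OC
F2 | step 7 | (E)-3-methoxypent-2-enoic acid | CO/C(CC)=C/C(=O)O
F3 | step 7 | (E)-3-methoxypent-2-enoyl chloride | CO/C(CC)=C/C(=O)Cl
F4 | step 4 | 2,2'-[2,4,6-tris(benzyloxy)-1,3-phenylene]diacetaldehyde | c1c(OCc2ccccc2)c(CC=O)c(OCc2ccccc2)c(CC=O)c1OCc1ccccc1
F5 | step 4 | 1,3,5-tris(benzyloxy)-2,4-bis(3,3-dibromoprop-2-en-1-yl)benzene | c1c(OCc2ccccc2)c(CC=C(Br)Br)c(OCc2ccccc2)c(CC=C(Br)Br)c1OCc1ccccc1
F6 | step 4 | dilithium acetylide of 1,3,5-tris(benzyloxy)-2,4-di(prop-2-yn-1-yl)benzene | c1c(OCc2ccccc2)c(CC#C[Li])c(OCc2ccccc2)c(CC#C[Li])c1OCc1ccccc1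
F7 | step 10 | 1,3,5-tris(benzyloxy)-2,4-bis{[2-(benzyloxy)-5-formyl-6-hydroxy-4-methoxy-3-methylphenyl]methyl}benzene | c1c(OCc2ccccc2)c(Cc2c(OCc3ccccc3)c(C)c(OC)c(C=O)c2O)c(OCc2ccccc2)c(Cc2c(OCc3ccccc3)c(C)c(OC)c(C=O)c2O)c1OCc1ccccc1
F8 | step 10 | 1,3,5-tris(benzyloxy)-2,4-bis{[2-(benzyloxy)-6-hydroxy-5-(1-hydroxybutyl)-4-methoxy-3-methylphenyl]methyl}benzene (diastereomer mixture) | c1c(OCc2ccccc2)c(Cc2c(OCc3ccccc3)c(C)c(OC)c(C(O)CCC)c2O)c(OCc2ccccc2)c(Cc2c(OCc3ccccc3)c(C)c(OC)c(C(O)CCC)c2O)c1OCc1ccccc1
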